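Ring A is the ester ring (C1 CO2Me, C2 Me, C3 O-aryl, C4 OH, C5 Me, C6 OH) and ring B the acid ring (C1' O-aryl, C2' CHO, C3' OH, C4' Cl, C5' Me, C6' CO2H).
Retrosynthesis: the C2'–CHO bond and the protecting groups go first; ring A is then cut at C5–C6, C3–C4 and C1–C6 into an aryloxy(vinyl)ketene and 1-(triisopropylsilyloxy)prop-1-yne; the acid chloride behind the ketene is cut at its sp3 C–O bond into a ring B phenol and a bromoglutaconate.
The cut is possible because in ring A the C6 hydroxyl stands para to the C3 aryl ether and meta to the C4 oxygen: C6 is a former ketene carbonyl, C3 the aryloxy-bearing ketene carbon, C4 and C5 the two carbons of a siloxyalkyne, and C2 and C1 a vinyl group that carries the ester.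
Forward: ring B phenol from orsellinic acid (ester, chlorine, silyl ether), Williamson ether with the bromide of dimethyl 3-methylglutaconate, monoacid, acid chloride; ring A, the only ring made, then arises in one operation ([2+2], four-electron opening, six-electron closure); desilylation, formylation at C2' and ester cleavage finish the route.
Stereochemistry: the target has no stereocentre; the racemic C–O carbon of the chain intermediates becomes C3 of the arene, and the only element to control is the E enoate of the acid chloride (thermodynamic preference, chromatography).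

Key step: step 9

Remark: orsellinic acid, dimethyl 3-methylglutaconate (sold as an E/Z mixture) and ethyl acetate are taken as purchased; ArB stands for 2-(tert-butoxycarbonyl)-4-chloro-3-methyl-5-(triisopropylsilyloxy)phenyl, the protected ring B.

Step 1
Reactants: 1 orsellinic acid (2,4-dihydroxy-6-methylbenzoic acid)
Product: 2 tert-butyl 2,4-dihydroxy-6-methylbenzoate
Conditions: tert-butyl 2,2,2-trichloroacetimidate, THF, 23 °C
Reagents that add atoms: tert-butyl 2,2,2-trichloroacetimidate, CC(C)(C)OC(=N)C(Cl)(Cl)Cl
Why: In this imidate esterification the carboxylic acid protonates the imidate and is O-alkylated by the tert-butyl cation equivalent so formed, whereas the much less acidic phenols do not activate the reagent and room temperature avoids decarboxylation of the electron-rich acid.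

Step 2
Reactants: 2 tert-butyl 2,4-dihydroxy-6-methylbenzoate
Product: 3 tert-butyl 3-chloro-4,6-dihydroxy-2-methylbenzoate
Conditions: SO2Cl2 (1 equiv), Et2O, 0 °C
Reagents that add atoms: sulfuryl chloride, O=S(=O)(Cl)Cl
Why: Electrophilic aromatic chlorination of 2,4-dihydroxy-6-methylbenzoyl compounds with one equivalent of SO2Cl2 goes to the carbon ortho to the free hydroxyl and para to the chelated one (next to the methyl group), as in the chlorination of orcylaldehyde, and ether at 0 °C tempers the HCl so that the tert-butyl ester should survive.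

Step 3
Reactants: 3 tert-butyl 3-chloro-4,6-dihydroxy-2-methylbenzoate
Product: 4 tert-butyl 3-chloro-6-hydroxy-2-methyl-4-(triisopropylsilyloxy)benzoate (ArB–OH)
Conditions: i-Pr3SiCl, imidazole, DMF, 0 → 23 °C
Reagents that add atoms: triisopropylsilyl chloride, CC(C)[Si](Cl)(C(C)C)C(C)C
Why: Imidazole-promoted O-silylation takes only the free and more acidic 4-OH, because the 6-OH is held in a hydrogen bond to the ester carbonyl and is shielded by the tert-butyl ester.

Step 4
Reactants: 5 dimethyl 3-methylglutaconate (dimethyl 3-methylpent-2-enedioate, E/Z mixture)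
Product: 6 dimethyl 4-bromo-3-methylpent-2-enedioate (racemic, E/Z mixture)
Conditions: N-bromosuccinimide, AIBN (cat.), PhCF3, 80 °C
Reagents that add atoms: N-bromosuccinimide, O=C1CCC(=O)N1Br
Why: In this Wohl–Ziegler bromination, hydrogen abstraction at the CH2 that is both allylic and α to an ester gives a radical delocalized over C2–C4 whose two termini both carry CO2Me, so bromine transfer to either end gives the same constitution.

Step 5
Reactants: 4 tert-butyl 3-chloro-6-hydroxy-2-methyl-4-(triisopropylsilyloxy)benzoate, 6 dimethyl 4-bromo-3-methylpent-2-enedioate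
Product: 7 dimethyl (E)-4-(ArB-oxy)-3-methylpent-2-enedioate (racemic)
Conditions: K2CO3, acetone, 0 → 23 °C
Reagents that add atoms: none
Why: This Williamson ether synthesis takes place at a secondary carbon activated by the adjacent ester and alkene, direct and allylic displacement converge on one constitution because both allyl termini bear CO2Me, the new stereocentre is racemic and is erased in step 9, and the E enoate (ester trans to the branched carbon) should be favoured and is freed from any Z isomer by chromatography.

Step 6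
Reactants: 7 dimethyl (E)-4-(ArB-oxy)-3-methylpent-2-enedioate
Product: 8 (E)-2-(ArB-oxy)-5-methoxy-3-methyl-5-oxopent-3-enoic acid (racemic)
Conditions: Me3SnOH, ClCH2CH2Cl, 60 °C; dilute HCl wash
Reagents that add atoms: trimethyltin hydroxide, C[Sn](C)(C)O
Why: In this trimethyltin hydroxide ester hydrolysis the tin-bound hydroxide should attack the more electrophilic, non-conjugated methyl ester next to the aryloxy group, while the β,β-disubstituted enoate ester, the hindered tert-butyl benzoate and the aryl silyl ether remain, and the absence of free base avoids deprotonation at C4 with double-bond shift or E/Z scrambling.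

Step 7
Reactants: 8 (E)-2-(ArB-oxy)-5-methoxy-3-methyl-5-oxopent-3-enoic acid
Product: 9 methyl (E)-4-(ArB-oxy)-5-chloro-3-methyl-5-oxopent-2-enoate (racemic, used crude)
Conditions: 1-chloro-N,N,2-trimethylprop-1-en-1-amine, CH2Cl2, 0 → 23 °C
Reagents that add atoms: 1-chloro-N,N,2-trimethylprop-1-en-1-amine, CC(C)=C(Cl)N(C)C
Why: Acid chloride formation with an α-chloroenamine runs through an acyloxyiminium ion under neutral conditions and releases only an amide, so no HCl threatens the tert-butyl ester, the silyl ether or the enoate geometry.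

Step 8
Reactants: 10 ethyl acetate
Product: 13 1-(triisopropylsilyloxy)prop-1-yne, via dibromoketone enolate 11 (not isolated), via lithium ynolate 12 (not isolated)
Conditions: CH2Br2, lithium 2,2,6,6-tetramethylpiperidide, THF, −78 °C, then 10; LiN(SiMe3)2; n-BuLi, −78 → 23 °C; i-Pr3SiCl, 0 °C
Reagents that add atoms: dibromomethane, BrCBr; triisopropylsilyl chloride, CC(C)[Si](Cl)(C(C)C)C(C)C
Why: In this Kowalski ynolate formation, acylation of dibromomethyllithium gives enolate 11, bromine–lithium exchange and a carbenoid 1,2-shift (Fritsch–Buttenberg–Wiechell type) give ynolate 12, and the bulky silyl chloride reacts at oxygen to give the siloxyalkyne.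

Step 9
Reactants: 9 methyl (E)-4-(ArB-oxy)-5-chloro-3-methyl-5-oxopent-2-enoate, 13 1-(triisopropylsilyloxy)prop-1-yne
Product: 18 methyl 3-(ArB-oxy)-6-hydroxy-2,5-dimethyl-4-(triisopropylsilyloxy)benzoate, via aryloxy(vinyl)ketene 14 (not isolated), via 4-vinylcyclobutenone 15 (not isolated), via dienylketene 16 (not isolated), via cyclohexa-2,4-dienone 17 (not isolated)
Conditions: Et3N, 13 (excess), toluene, 23 °C, slow addition of 9; then 90 °C
Reagents that add atoms: none
Why: Proposed new method: Et3N removes the C4–H of 9 (α to the acid chloride, α to oxygen and vinylogously activated by the ester) and loss of chloride gives ketene 14, which siloxyalkyne 13 traps in a [2+2] cycloaddition (its methyl-bearing carbon to the ketene carbonyl carbon, its silyloxy carbon to the aryloxy carbon; C5–C6 and C3–C4 of ring A) to give the transient four-membered ring of 15. On heating, 15 opens in a conrotatory four-electron process (aryloxy donor outward, vinyl inward) to dienylketene 16, whose thermal disrotatory six-electron electrocyclization closes the six-membered carbocycle of ring A through the C6–C1 bond to give dienone 17, and enolization gives phenol 18. The closest known reaction types are the Danheiser benzannulation of siloxyalkynes with vinylketenes made by cyclobutenone opening or photochemical Wolff rearrangement, and the [2+2] cycloaddition of alkoxy- and siloxyalkynes with ketenes made from acid chlorides and Et3N; what is untested is an α-aryloxy vinylketene generated by dehydrochlorination in the presence of the alkyne. No stereocentre is created, and the racemic centre of 9 becomes sp-hybridized in 14. The step needs a single [2+2] regiochemistry, which the polarization of the ynol ether (nucleophilic at the carbon remote from oxygen) and the electrophilic ketene carbonyl carbon secure, and it needs the E enoate of 9, which holds the ester carbonyl away from the ketene so that oxa-electrocyclization to a 2-pyranone cannot compete. Slow addition of 9 keeps the ketene concentration low against dimerization, and because the cycloaddition is complete at 23 °C before the flask is heated, no ketene 14 is left to acylate phenol 18.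

Step 10
Reactants: 18 methyl 3-(ArB-oxy)-6-hydroxy-2,5-dimethyl-4-(triisopropylsilyloxy)benzoate
Product: 19 methyl 3-[2-(tert-butoxycarbonyl)-4-chloro-5-hydroxy-3-methylphenoxy]-4,6-dihydroxy-2,5-dimethylbenzoate
Conditions: Bu4NF, AcOH, THF, 0 → 23 °C
Reagents that add atoms: none
Why: Fluoride-mediated desilylation cleaves both aryl triisopropylsilyl ethers, the acetic acid buffer keeps the liberated phenols protonated, and neither the hindered tert-butyl ester nor the methyl ester reacts.

Step 11
Reactants: 19 methyl 3-[2-(tert-butoxycarbonyl)-4-chloro-5-hydroxy-3-methylphenoxy]-4,6-dihydroxy-2,5-dimethylbenzoate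
Product: 20 methyl 3-[2-(tert-butoxycarbonyl)-4-chloro-6-formyl-5-hydroxy-3-methylphenoxy]-4,6-dihydroxy-2,5-dimethylbenzoate
Conditions: MgCl2, Et3N, (CH2O)n, THF, 65 °C
Reagents that add atoms: paraformaldehyde (as formaldehyde), C=O
Why: In this Casnati–Skattebøl ortho-formylation the magnesium phenoxide of ring B delivers coordinated formaldehyde to its only free ortho carbon (C2'), a second formaldehyde accepts hydride from the benzylic alkoxide to give the aldehyde, and no other ring carbon in the molecule bears hydrogen.

Step 12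
Reactants: 20 methyl 3-[2-(tert-butoxycarbonyl)-4-chloro-6-formyl-5-hydroxy-3-methylphenoxy]-4,6-dihydroxy-2,5-dimethylbenzoate
Product: 21 5-chloro-2-[2,4-dihydroxy-5-(methoxycarbonyl)-3,6-dimethylphenoxy]-3-formyl-4-hydroxy-6-methylbenzoic acid (CNP0210944.0)
Conditions: CF3CO2H, CH2Cl2, 0 → 23 °C
Reagents that add atoms: none
Why: Acidolysis of the tert-butyl ester by alkyl–oxygen cleavage with loss of isobutene leaves the methyl ester untouched, the two fully substituted rings cannot be C-alkylated, and without carboxyl activation no lactonization onto the neighbouring phenol is expected.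

Compound list
1 | orsellinic acid (2,4-dihydroxy-6-methylbenzoic acid) | Cc1cc(O)cc(O)c1C(=O)O | starting material
2 | tert-butyl 2,4-dihydroxy-6-methylbenzoate | Cc1cc(O)cc(O)c1C(=O)OC(C)(C)C | intermediate
3 | tert-butyl 3-chloro-4,6-dihydroxy-2-methylbenzoate | Cc1c(Cl)c(O)cc(O)c1C(=O)OC(C)(C)C | intermediate
4 | tert-butyl 3-chloro-6-hydroxy-2-methyl-4-(triisopropylsilyloxy)benzoate | Cc1c(Cl)c(O[Si](C(C)C)(C(C)C)C(C)C)cc(O)c1C(=O)OC(C)(C)C | intermediate
5 | dimethyl 3-methylglutaconate (dimethyl 3-methylpent-2-enedioate, E/Z mixture) | COC(=O)CC(C)=CC(=O)OC | starting material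
6 | dimethyl 4-bromo-3-methylpent-2-enedioate (racemic; E/Z mixture, E isomer drawn) | COC(=O)/C=C(C)/C(Br)C(=O)OC | intermediate
7 | dimethyl (E)-4-[2-(tert-butoxycarbonyl)-4-chloro-3-methyl-5-(triisopropylsilyloxy)phenoxy]-3-methylpent-2-enedioate (racemic) | COC(=O)/C=C(C)/C(Oc1cc(O[Si](C(C)C)(C(C)C)C(C)C)c(Cl)c(C)c1C(=O)OC(C)(C)C)C(=O)OC | intermediate
8 | (E)-2-[2-(tert-butoxycarbonyl)-4-chloro-3-methyl-5-(triisopropylsilyloxy)phenoxy]-5-methoxy-3-methyl-5-oxopent-3-enoic acid (racemic) | COC(=O)/C=C(C)/C(Oc1cc(O[Si](C(C)C)(C(C)C)C(C)C)c(Cl)c(C)c1C(=O)OC(C)(C)C)C(=O)O | intermediate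
9 | methyl (E)-4-[2-(tert-butoxycarbonyl)-4-chloro-3-methyl-5-(triisopropylsilyloxy)phenoxy]-5-chloro-3-methyl-5-oxopent-2-enoate (racemic) | COC(=O)/C=C(C)/C(Oc1cc(O[Si](C(C)C)(C(C)C)C(C)C)c(Cl)c(C)c1C(=O)OC(C)(C)C)C(Cl)=O | intermediate
10 | ethyl acetate | CCOC(C)=O | starting material
11 | lithium 1,1-dibromoprop-1-en-2-olate (enolate of 1,1-dibromopropan-2-one, formed in the flask) | [Li+].CC([O-])=C(Br)Br | intermediate
12 | lithium prop-1-yn-1-olate (formed in the flask) | [Li+].CC#C[O-] | intermediate
13 | 1-(triisopropylsilyloxy)prop-1-yne | CC#CO[Si](C(C)C)(C(C)C)C(C)C | intermediate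
14 | methyl (E)-4-[2-(tert-butoxycarbonyl)-4-chloro-3-methyl-5-(triisopropylsilyloxy)phenoxy]-3-methyl-5-oxopenta-2,4-dienoate (ketene, formed in the flask) | COC(=O)/C=C(C)/C(Oc1cc(O[Si](C(C)C)(C(C)C)C(C)C)c(Cl)c(C)c1C(=O)OC(C)(C)C)=C=O | intermediate
15 | methyl (E)-3-{1-[2-(tert-butoxycarbonyl)-4-chloro-3-methyl-5-(triisopropylsilyloxy)phenoxy]-3-methyl-4-oxo-2-(triisopropylsilyloxy)cyclobut-2-en-1-yl}but-2-enoate (racemic, formed in the flask) | CC1=C(O[Si](C(C)C)(C(C)C)C(C)C)C(Oc2cc(O[Si](C(C)C)(C(C)C)C(C)C)c(Cl)c(C)c2C(=O)OC(C)(C)C)(/C(C)=C/C(=O)OC)C1=O | intermediate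
16 | methyl (2E,4Z)-4-[2-(tert-butoxycarbonyl)-4-chloro-3-methyl-5-(triisopropylsilyloxy)phenoxy]-3,6-dimethyl-7-oxo-5-(triisopropylsilyloxy)hepta-2,4,6-trienoate (formed in the flask) | CC(=C=O)/C(O[Si](C(C)C)(C(C)C)C(C)C)=C(Oc1cc(O[Si](C(C)C)(C(C)C)C(C)C)c(Cl)c(C)c1C(=O)OC(C)(C)C)\C(C)=C\C(=O)OC | intermediate
17 | methyl 3-[2-(tert-butoxycarbonyl)-4-chloro-3-methyl-5-(triisopropylsilyloxy)phenoxy]-2,5-dimethyl-6-oxo-4-(triisopropylsilyloxy)cyclohexa-2,4-diene-1-carboxylate (racemic, formed in the flask) | COC(=O)C1C(C)=C(Oc2cc(O[Si](C(C)C)(C(C)C)C(C)C)c(Cl)c(C)c2C(=O)OC(C)(C)C)C(O[Si](C(C)C)(C(C)C)C(C)C)=C(C)C1=O | intermediate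
18 | methyl 3-[2-(tert-butoxycarbonyl)-4-chloro-3-methyl-5-(triisopropylsilyloxy)phenoxy]-6-hydroxy-2,5-dimethyl-4-(triisopropylsilyloxy)benzoate | COC(=O)c1c(C)c(Oc2cc(O[Si](C(C)C)(C(C)C)C(C)C)c(Cl)c(C)c2C(=O)OC(C)(C)C)c(O[Si](C(C)C)(C(C)C)C(C)C)c(C)c1O | intermediate
19 | methyl 3-[2-(tert-butoxycarbonyl)-4-chloro-5-hydroxy-3-methylphenoxy]-4,6-dihydroxy-2,5-dimethylbenzoate | COC(=O)c1c(C)c(Oc2cc(O)c(Cl)c(C)c2C(=O)OC(C)(C)C)c(O)c(C)c1O | intermediate
20 | methyl 3-[2-(tert-butoxycarbonyl)-4-chloro-6-formyl-5-hydroxy-3-methylphenoxy]-4,6-dihydroxy-2,5-dimethylbenzoate | COC(=O)c1c(C)c(Oc2c(C=O)c(O)c(Cl)c(C)c2C(=O)OC(C)(C)C)c(O)c(C)c1O | intermediate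
21 | 5-chloro-2-[2,4-dihydroxy-5-(methoxycarbonyl)-3,6-dimethylphenoxy]-3-formyl-4-hydroxy-6-methylbenzoic acid | COC(=O)c1c(C)c(Oc2c(C=O)c(O)c(Cl)c(C)c2C(=O)O)c(O)c(C)c1O | target

Total step count: 12. Longest linear sequence: 10 steps (steps 1, 2, 3, 5, 6, 7, 9, 10, 11, 12, from orsellinic acid).

Steps most likely to fail

Step 9 (the step labelled as a new method). Dimerization or amine-induced oligomerization of the ketene, protonation of the siloxyalkyne by the ammonium salt during heating, or isomerization of the enoate followed by oxa-electrocyclization may outpace the [2+2] step. The fallback gives up the annulation and joins two finished rings by a copper-catalysed Ullmann diaryl ether synthesis, all of it known chemistry. It sets out from phenol 4. Purchased methyl 2,4-dihydroxy-3,6-dimethylbenzoate F1 is iodinated at its only free ring carbon (N-iodosuccinimide, MeCN) to methyl 4,6-dihydroxy-3-iodo-2,5-dimethylbenzoate F2. Protection (NaH, MeOCH2Cl, DMF) gives methyl 3-iodo-4,6-bis(methoxymethoxy)-2,5-dimethylbenzoate F3. Coupling of F3 with 4 (CuI, picolinic acid, K3PO4, DMSO, 80 °C) should give methyl 3-(ArB-oxy)-4,6-bis(methoxymethoxy)-2,5-dimethylbenzoate F4; the silyl ether of 4 is the weak point under this base. Bu4NF and then dilute HCl in methanol remove the silyl ether and the two methoxymethyl ethers, and the route is rejoined at 19.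

Step 6. Chemoselectivity between the two methyl esters may be lost, or the double bond may first migrate into conjugation with the aryloxy-bearing ester (in step 5 or here, through the extended enolate), which would turn the hydrolysis to the other ester. The fallback marks the ester to be cleaved by construction. It sets out from phenol 4. Alkylation with allyl bromoacetate (K2CO3, acetone) gives allyl 2-(ArB-oxy)acetate F5. Its lithium enolate (LiN(SiMe3)2, THF, −78 °C) adds in a Michael reaction to methyl but-2-ynoate and, after proton transfer and a buffered cold quench, should give 1-allyl 5-methyl (E)-2-(ArB-oxy)-3-methylpent-3-enedioate F6. Pd(PPh3)4 and morpholine then remove only the allyl ester, and the route is rejoined at acid 8.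

Step 11. Attack at the crowded carbon between two oxygen substituents of a phenoxide deactivated by its para ester may be slow, and the reaction may stall at the hydroxymethyl stage. The fallback separates the C–C bond formation from the oxidation. It sets out from 19. PhB(OH)2, paraformaldehyde and catalytic propionic acid in toluene at reflux tether formaldehyde to the ring B phenol and should give the 2-phenyl-4H-1,3,2-benzodioxaborin F7. Exchange with propane-1,3-diol frees the 2-(hydroxymethyl)phenol F8, and MnO2 in CH2Cl2 oxidizes the benzylic alcohol, so that the route is rejoined at aldehyde 20.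

Further compounds
F1 | step 9 | methyl 2,4-dihydroxy-3,6-dimethylbenzoate (purchased) | COC(=O)c1c(C)cc(O)c(C)c1O
F2 | step 9 | methyl 4,6-dihydroxy-3-iodo-2,5-dimethylbenzoate | COC(=O)c1c(C)c(I)c(O)c(C)c1O
F3 | step 9 | methyl 3-iodo-4,6-bis(methoxymethoxy)-2,5-dimethylbenzoate | COC(=O)c1c(C)c(I)c(OCOC)c(C)c1OCOC
F4 | step 9 | methyl 3-[2-(tert-butoxycarbonyl)-4-chloro-3-methyl-5-(triisopropylsilyloxy)phenoxy]-4,6-bis(methoxymethoxy)-2,5-dimethylbenzoate | COC(=O)c1c(C)c(Oc2cc(O[Si](C(C)C)(C(C)C)C(C)C)c(Cl)c(C)c2C(=O)OC(C)(C)C)c(OCOC)c(C)c1OCOC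
F5 | step 6 | allyl 2-[2-(tert-butoxycarbonyl)-4-chloro-3-methyl-5-(triisopropylsilyloxy)phenoxy]acetate | C=CCOC(=O)COc1cc(O[Si](C(C)C)(C(C)C)C(C)C)c(Cl)c(C)c1C(=O)OC(C)(C)C
F6 | step 6 | 1-allyl 5-methyl (E)-2-[2-(tert-butoxycarbonyl)-4-chloro-3-methyl-5-(triisopropylsilyloxy)phenoxy]-3-methylpent-3-enedioate (racemic) | COC(=O)/C=C(C)/C(Oc1cc(O[Si](C(C)C)(C(C)C)C(C)C)c(Cl)c(C)c1C(=O)OC(C)(C)C)C(=O)OCC=C
F7 | step 11 | tert-butyl 7-chloro-5-[2,4-dihydroxy-5-(methoxycarbonyl)-3,6-dimethylphenoxy]-8-methyl-2-phenyl-4H-1,3,2-benzodioxaborine-6-carboxylate | COC(=O)c1c(C)c(Oc2c3COB(c4ccccc4)Oc3c(Cl)c(C)c2C(=O)OC(C)(C)C)c(O)c(C)c1O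
F8 | step 11 | methyl 3-[2-(tert-butoxycarbonyl)-4-chloro-5-hydroxy-6-(hydroxymethyl)-3-methylphenoxy]-4,6-dihydroxy-2,5-dimethylbenzoate | COC(=O)c1c(C)c(Oc2c(CO)c(O)c(Cl)c(C)c2C(=O)OC(C)(C)C)c(O)c(C)c1O
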